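The cyclohex-3-en-1-ol ring of the terpinen-4-yl unit is disconnected at two opposite single bonds: C1–C2 (carbinol carbon to the allylic CH2) and C4–C5 (methyl-bearing alkene carbon to ring CH2). One flask makes both from 1-isopropylcyclopropanol and (E)-crotyl diethyl phosphate: ring opening to a zinc homoenolate, enantioselective copper-catalysed SN2′ allylation to (R)-2,6-dimethyloct-7-en-3-one, then a carbonyl-ene closure that relays the C–H stereocentre to the quaternary carbinol carbon. The step exploits the homoallylic alcohol array C1(OH)–C2–C3=C4 and the 1,4-relation of C1 and C4 across the ring. Acylation with 3,5-dibromo-4-methoxybenzoyl chloride and double prenylation complete the target.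

Key step: step 3

Remark: the ene closure is taken to be concerted, so oxygen becomes bonded on the ring face that loses the hydrogen; on that basis (6R)-6 leads to (R)-7. Compounds 8 and 12 (as a THF solution) are taken as commercial.

Step 1
Reactants: 1 methyl 2-methylpropanoate
Product: 2 1-(propan-2-yl)cyclopropan-1-ol
Conditions: EtMgBr (2.4 equiv), Ti(OiPr)4 (0.2 equiv), Et2O, 0 °C to rt; aq. NH4Cl
Reagents that add atoms: ethylmagnesium bromide, CC[Mg]Br
Why: Kulinkovich reaction: the titanacyclopropane formed from Ti(OiPr)4 and two ethyl groups adds twice to the ester carbonyl and supplies both ring CH2 groups; no stereocentre is formed.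

Step 2
Reactants: 3 (E)-but-2-en-1-ol
Product: 4 (E)-but-2-en-1-yl diethyl phosphate
Conditions: ClP(O)(OEt)2, Et3N, DMAP (cat.), CH2Cl2, 0 °C
Reagents that add atoms: diethyl chlorophosphate, CCOP(=O)(Cl)OCC
Why: O-phosphorylation of a primary allylic alcohol by nucleophilic substitution at phosphorus; the E alkene is not touched.

Step 3
Reactants: 2 1-(propan-2-yl)cyclopropan-1-ol; 4 (E)-but-2-en-1-yl diethyl phosphate
Product: 7 (1R)-4-methyl-1-(propan-2-yl)cyclohex-3-en-1-ol, via ethyl(4-methyl-3-oxopentyl)zinc 5 (not isolated), via (6R)-2,6-dimethyloct-7-en-3-one 6 (not isolated)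
Conditions: (a) Et2Zn (1.1 equiv), THF, 0 °C to rt; (b) 4, (CuOTf)2·C6H6 (2.5 mol %), chiral sulfonate-bearing N-heterocyclic carbene ligand (5 mol %, enantiomer chosen for 6R), −15 °C; (c) same flask, THF exchanged for CH2Cl2 under vacuum, Me2AlCl (3 equiv), −78 to 0 °C; aq. NH4Cl, aq. potassium sodium tartrate
Reagents that add atoms: none
Why: Proposed new method: Et2Zn deprotonates 2 and strain-driven cleavage of one of its two equivalent ring bonds gives zinc homoenolate 5, whose alkyl group is passed to a chiral monovalent copper complex and attacks the methyl-bearing alkene carbon of 4 in an SN2′ substitution with loss of phosphate, forming the C5–C6 bond of 6. The closest known reaction types are the copper-mediated SN2′ allylation of cyclopropanol-derived zinc homoenolates and the copper-catalysed enantioselective allylic alkylation of allylic phosphates with alkylzinc reagents, whose union is untested; the ligand selects the face of the E alkene and so sets C6 as R, which requires isomerically pure 4 and γ-selectivity, favoured by the phosphate leaving group. Me2AlCl then complexes the ketone and triggers an intramolecular carbonyl-ene reaction of known type: the terminal alkene carbon bonds to the carbonyl carbon (six-membered closure, exo at the carbonyl, alkene endocyclic) while the allylic hydrogen on C6 migrates to oxygen through a boat-like bicyclic array. Since that hydrogen is the only allylic one and must leave from the face on which oxygen sits, the configuration of C6 is relayed to the new quaternary carbinol carbon and (6R)-6 should give (R)-7. Attack through the internal alkene carbon would close a five-membered ring with no transferable hydrogen in reach, so ring size secures the regiochemistry, and loss of methane from the aluminium alkoxide makes the closure irreversible.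

Step 4
Reactants: 8 3,5-dibromo-4-methoxybenzoic acid; 7 (1R)-4-methyl-1-(propan-2-yl)cyclohex-3-en-1-ol
Product: 11 (1R)-4-methyl-1-(propan-2-yl)cyclohex-3-en-1-yl 3,5-dibromo-4-methoxybenzoate, via 3,5-dibromo-4-methoxybenzoyl chloride 9 (not isolated), via lithium (1R)-4-methyl-1-(propan-2-yl)cyclohex-3-en-1-olate 10 (not isolated)
Conditions: 8, (COCl)2, DMF (cat.), CH2Cl2, rt, evaporate; 7, n-BuLi, THF, −78 °C; then 9, −78 °C to rt
Reagents that add atoms: none
Why: Acid chloride formation followed by acylation of the preformed lithium alkoxide (nucleophilic acyl substitution), the usual answer to a hindered tertiary alcohol; the carbinol C–O bond is not broken, so the R configuration is kept.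

Step 5
Reactants: 11 (1R)-4-methyl-1-(propan-2-yl)cyclohex-3-en-1-yl 3,5-dibromo-4-methoxybenzoate; 12 (3-methylbut-2-en-1-yl)zinc bromide
Product: 13 (1R)-4-methyl-1-(propan-2-yl)cyclohex-3-en-1-yl 4-methoxy-3,5-bis(3-methylbut-2-en-1-yl)benzoate
Conditions: 12 (3 equiv), Pd(OAc)2 (4 mol %), 2-dicyclohexylphosphino-2′,6′-bis(dimethylamino)biphenyl (8 mol %), THF, rt
Reagents that add atoms: none
Why: Twofold Negishi coupling; with this biaryl phosphine, reductive elimination from the σ-allylpalladium intermediate should outrun allyl transposition and give the linear prenyl groups, while the homoallylic tertiary ester and the ring alkene are inert to palladium and to the allylzinc reagent.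

Compound list
1 | methyl 2-methylpropanoate | COC(=O)C(C)C | starting material
2 | 1-(propan-2-yl)cyclopropan-1-ol | CC(C)C1(O)CC1 | intermediate
3 | (E)-but-2-en-1-ol | C/C=C/CO | starting material
4 | (E)-but-2-en-1-yl diethyl phosphate | C/C=C/COP(=O)(OCC)OCC | intermediate
5 | ethyl(4-methyl-3-oxopentyl)zinc | CC[Zn]CCC(=O)C(C)C | intermediate
6 | (6R)-2,6-dimethyloct-7-en-3-one | CC(C)C(=O)CC[C@@H](C)C=C | intermediate
7 | (1R)-4-methyl-1-(propan-2-yl)cyclohex-3-en-1-ol, (R)-terpinen-4-ol | O[C@@]1(C(C)C)CC=C(C)CC1 | intermediate
8 | 3,5-dibromo-4-methoxybenzoic acid | COc1c(Br)cc(C(=O)O)cc1Br | starting material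
9 | 3,5-dibromo-4-methoxybenzoyl chloride | COc1c(Br)cc(C(=O)Cl)cc1Br | intermediate
10 | lithium (1R)-4-methyl-1-(propan-2-yl)cyclohex-3-en-1-olate | [Li+].[O-][C@@]1(C(C)C)CC=C(C)CC1 | intermediate
11 | (1R)-4-methyl-1-(propan-2-yl)cyclohex-3-en-1-yl 3,5-dibromo-4-methoxybenzoate | COc1c(Br)cc(C(=O)O[C@@]2(C(C)C)CC=C(C)CC2)cc1Br | intermediate
12 | (3-methylbut-2-en-1-yl)zinc bromide | CC(C)=CC[Zn]Br | starting material
13 | (1R)-4-methyl-1-(propan-2-yl)cyclohex-3-en-1-yl 4-methoxy-3,5-bis(3-methylbut-2-en-1-yl)benzoate | COc1c(CC=C(C)C)cc(C(=O)O[C@@]2(C(C)C)CC=C(C)CC2)cc1CC=C(C)C | target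

Total step count: 5
Longest linear sequence: 4 steps (1 → 2 → 7 → 11 → 13)

Steps most likely to fail

Step 3. The allylation stage may discriminate poorly between the faces of the small crotyl unit, and ethyl may be transferred from zinc in competition with the homoenolate. In the closure stage the aluminium-complexed ketone may ionise to a cyclohexyl cation (hydride shift, chloride capture, ether bridging) instead of passing through the concerted hydrogen transfer, which would erode the chirality relay. The fallback uses known chemistry and sets out from 2. Aerobic ring opening (Pd(OAc)2, pyridine, O2, toluene, 80 °C) should give 4-methylpent-1-en-3-one F1. Organocatalytic Michael addition of propanal to F1 under a diphenylprolinol methyl ether (enantiomer chosen for 2R) should give (2R)-2,6-dimethyl-5-oxoheptanal F2. Wittig methylenation of the aldehyde alone (Ph3P=CH2 from Ph3PCH3Br and KN(SiMe3)2, THF, −78 °C) comes back to the route at 6, now isolated and assayed. Compound 6 is then closed to 7 with Me2AlCl in a flask of its own, or thermally in a sealed tube if the Lewis acid ionises it.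

Step 5. Allyl transposition at palladium may give branched 1,1-dimethylallyl isomers, and the sequence may stall after the first coupling at the dibromide. The fallback sets out from 11. Twofold Stille allylation with allyltributylstannane (Pd(PPh3)4, toluene, 100 °C), which has no regiochemical ambiguity, should give (1R)-4-methyl-1-(propan-2-yl)cyclohex-3-en-1-yl 4-methoxy-3,5-di(prop-2-en-1-yl)benzoate F3. Cross-metathesis with excess 2-methylbut-2-ene (second-generation Grubbs catalyst, CH2Cl2, 40 °C) should turn both allyl groups into prenyl groups and comes back at 13; the trisubstituted ring alkene is too hindered to take part.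

Step 4. Acyl transfer to the congested tertiary alkoxide may be slow, leaving the alkoxide to be quenched by adventitious proton sources before it is acylated. The fallback sets out from 9 and neutral 7. AgOSO2CF3 in CH2Cl2 at −78 °C should convert 9 into the far more electrophilic 3,5-dibromo-4-methoxybenzoyl trifluoromethanesulfonate F4. F4 acylates the free alcohol 7 in the presence of 2,6-di-tert-butyl-4-methylpyridine, with no strong base, and comes back at 11.

Further compounds
F1 | step 3 | 4-methylpent-1-en-3-one | CC(C)C(=O)C=C
F2 | step 3 | (2R)-2,6-dimethyl-5-oxoheptanal | CC(C)C(=O)CC[C@@H](C)C=O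
F3 | step 5 | (1R)-4-methyl-1-(propan-2-yl)cyclohex-3-en-1-yl 4-methoxy-3,5-di(prop-2-en-1-yl)benzoate | COc1c(CC=C)cc(C(=O)O[C@@]2(C(C)C)CC=C(C)CC2)cc1CC=C
F4 | step 4 | 3,5-dibromo-4-methoxybenzoyl trifluoromethanesulfonate | COc1c(Br)cc(C(=O)OS(=O)(=O)C(F)(F)F)cc1Br
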